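Before you touch birch at 5.0 h, decide what is left to win. Reckon with what is left, not with what is made.

| setting | birch | cedar | flask |
|---|---|---|---|
| solid substrate | 10 mM | 15 mM | 10 mM |
| reagent | 12 mM | 12 mM | 12.0 mM |
| temperature | 50 °C | 35 °C | 50 °C |
| remark | the very flask that is asked about, followed so far | run made earlier |  |
| time |  |  | 5.0 h |

birch run (percent of the solid substrate charged)

| time / h | target / % | solid substrate / % |
|---|---|---|
| 0.500 | 10.2 | 17.6 |
| 1.33 | 30.9 | 0.7 |
| 2.50 | 38.6 | 0 |
| 4.00 | 42.1 | 0 |

cedar run (percent of the solid substrate charged)

| time / min | target / % | solid substrate / % |
|---|---|---|
| 30.0 | 1.9 | 60.9 |
| 60.0 | 4.6 | 25.2 |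
| 120 | 15.0 | 0.5 |

(standard deviation of a reading: 1 percentage point)

- north: at 5.0 h raise the temperature by 20 K, then wait 5.0 h
- south-east: at 5.0 h add reagent, 50.0% of the amount charged, then wait 5.0 h
- south-west: change nothing and wait 5.0 h more
- north-west: at 5.0 h take out 90% of the target then present, then wait 5.0 h

1. target, in percent of the solid substrate first charged, at 5.0 h
2. the remedy with the largest gain of target, or "none" below 2 percentage points (north / south-east / south-west / north-west / none)
3. target present, with what was taken out counted in, in percent of the solid substrate first charged, after south-west
4. target present, with what was taken out counted in, in percent of the solid substrate first charged, after north-west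

- given per volume of solution although it is solid: solid substrate
- target that was removed still counts
- steps under discussion: starting material -> intermediate; reagent + intermediate -> target; starting material -> side product; solid substrate <-> starting material
- at the start none of the solid substrate is in solution
- additions bring no volume worth counting

Keep a ledger of the solid substrate, the limiting reagent, because birch holds 10 mM of it against 12.0 mM of reagent. Book every entry in percent of that charge. The first entry, undissolved solid, reads 0% at 2.50 h, so from there on the solid feeds nothing. The second entry, target, reads 42.1% at 4.00 h, which leaves c(reagent) near 7.79 mM.

Next comes the share still on its way to target. Compare the mean speed of target between the last readings with the speed one interval earlier. Their ratio gives a fall of 0.777 h⁻¹. Dividing the speed at 4.00 h by this constant puts 1.68% still to come then. That is a small draw on the reagent, so treat the last step as pseudo-first-order, shrinking by the same factor each hour.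

Call 0.772% the open share: the part of the charge that, at 5.0 h, will still become target. Birch's target then stands near 43.0% and its ceiling near 43.8%. The last entry, side product by difference, closes the books at 56.2%.

Hold each remedy against the open share, because the listed steps lead nowhere back from side product or target. Birch's open share is smaller than 2 percentage points, so commit to none, but as an estimate and not a bound: it comes from differences of readings that each scatter by 1 point, and the readings alone do not exclude a larger share.

The forecast gives 43.3%, a little above my figure, with 44.1% after south-west, 44.1% after north-west and none as best, holding that “Heat or extra reagent can only speed up that last point”.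

Birch gives 42.4% at 5.0 h, 42.6% after south-west and 42.6% after north-west, and the best remedy is none: each option brings 0.19 points. Birch's open share proves smaller than my estimate, with 0.195% of intermediate beside 0% of starting material.

starting material → intermediate (k = 0.200 min⁻¹, Ea = 90.0 kJ mol⁻¹); reagent + intermediate → target (k = 2.30 M⁻¹ min⁻¹, Ea = 76.0 kJ mol⁻¹); starting material → side product (k = 0.270 min⁻¹, Ea = 82.0 kJ mol⁻¹); solid substrate ⇌ starting material, rate k4*(cs4 - [starting material]) while solid is left; crystals form when [starting material] > cs4 (solubility = 3.70 mM, k = 0.0860 min⁻¹); (constants at 50 °C) In birch, intermediate's half-life with reagent as charged is 0.42 h, far shorter than the 5.0 h elapsed. The neighbour with 4.8 mM of reagent books the same side product, 57.4%, and target 33.5%, but its open share at 5.00 h exceeds 2 points, standing at 9.08%.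

(The earlier runs and the new flask were generated by integration from invented constants; scatter was added.)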